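## Structural features

The target is a 1,3,4-trisubstituted benzene: in thymol numbering C7 is the benzylic CH2 on C1, the phenol oxygen sits on C3, and C4 carries C8, the quaternary carbon of a 2,2-disubstituted oxirane (C8–C9–O) that also bears the acyloxymethyl carbon C10. Three esters decorate this core, a (Z)-2-methylbut-2-enoate (angelate) on the phenol oxygen and two (R)-2-methylbutanoates on O7 and O10. There are three stereocentres, C8 (R) and the two α-carbons of the saturated acyl groups (both R), plus the Z double bond; none is adjacent to another, so nothing can relay configuration to C8, and the acyl stereocentres and the alkene geometry are bought with the acids. The oxirane is tertiary, benzylic and ortho to an oxygen donor, so acid opens or rearranges it (Meinwald type), and a free phenol beside it can attack it intramolecularly. The angelate isomerises to the tiglate by addition–elimination and is an activated aryl ester, the C7 ester is benzylic and rules out hydrogenolysis, and the α-carbons of the saturated esters would epimerise under strong base. The real difficulty is C8: fully substituted, without hydrogen, and flanked by two CH2–O arms (C9 and C10) that differ only in the oxygen to which each is bound. That near-symmetry is what the key step exploits: if C9 and C10 are tied to one oxygen in a four-membered ring, C8 becomes C3 of an achiral 3-aryl-oxetan-3-ol. The stereochemical problem then shrinks to choosing which of two enantiotopic ring CH2–O bonds to break, and the tertiary oxygen on C8 is placed to close the oxirane onto the carbon that received the nucleophile.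

## Logic of the disconnections

**18 ⇒ 14 + 15.** The aryl O–C(=O) bond of the angelate is cut and the phenol oxygen is capped as the allyl ether in 14. The Z-enoate is the group most easily damaged, so it goes on last, and the cut leaves a diester that tolerates base and nucleophiles better. The forward step must remove the allyl group with Pd(PPh3)4, a zerovalent palladium complex, without touching oxirane or esters. It must not let the free phenol 16 stand next to the oxirane, and it must transfer the acyl group of 15 through 17 without Z-to-E isomerisation.

**14 ⇒ 12 + 13 (two equivalents).** Both alkyl O–C(=O) bonds, at O7 and O10, are cut together. The two acyl groups are identical, so one operation with two equivalents of the acid serves both hydroxyls and O7 never has to be told apart from O10. The forward step must acylate under non-acidic conditions, because the oxirane of 12 is tertiary and benzylic, and must not epimerise the α-carbon of 13.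

**12 ⇒ 10.** The C9–O bond of the oxirane is cut (retro 3-exo-tet), C9 takes bromine, and the three hydroxyls are silylated. The acid-labile ring becomes a robust bromohydrin ether, and the C9 arm (CH2Br) and the C10 arm (CH2OSi) become the two halves of an opened four-membered ring. The forward step needs all three silyl groups to fall in one fluoride treatment, and the tertiary alkoxide of 11 to close the three-membered ring faster than the primary alkoxide recloses the four-membered one. Freeing both alkoxides at once with fluoride serves this better than methanolysis, which would uncover the primary oxygen first. No bond at C8 is made or broken.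

**10 ⇒ 8 + 9.** The C9–Br and O10–Si bonds are cut and C9 is reconnected to O10. The stereocentre vanishes: 8 has a mirror plane through C8, and the only task left is to distinguish its two enantiotopic ring CH2 groups. The forward step needs a chiral catalyst that does this, and a substrate with no free hydroxyl and no silyl ether that 9 could attack. Hence the Me3Si cap on the tertiary oxygen and a bulky i-Pr3Si group, chosen over a smaller silyl ether, on O7.

**8 ⇒ 7 ⇒ 4 + 5.** After the tertiary O–Si bond is removed, the aryl C4–C8 bond is cut. It is the only skeletal bond the route has to make, and it splits the molecule into a purchasable ketone 5 and an aryl bromide. The forward step demands bromine–lithium exchange to 6 in the presence of an allyl ether, and clean addition to a ketone that a base could also deprotonate.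

**4 ⇒ 3 ⇒ 2 ⇒ 1.** The O7–Si bond is cut, C7 is raised from alcohol to ester oxidation level, and the allyl O–C bond is cut. 1 already carries the three substituents in the 1,3,4 pattern, so no aromatic substitution is needed. The forward steps are routine, but the order matters: the phenol is allylated before hydride reduction, and the alcohol is silylated before the organolithium step.

## Other disconnections considered

Alternative 1: The cut removes the oxirane methylene, breaking C8–C9 and C9–O, and leads back to the aryl silyloxymethyl ketone A2.

- Forward key step: a methylene group is transferred from deprotonated trimethylsulfoxonium iodide A3 to A2 under LaLi3(binaphthoxide)3 catalysis. This forms C8–C9 and then closes the ring by O–C9 bond formation, giving oxirane A1.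
- In its favour: a skeletal C–C bond, the final ring and the stereocentre are made together, and C8 is born in its final setting with no ring contraction and no halide. A2 is one acylation away from an aryllithium of the type of 6, and A1 needs only fluoride to reach 12.
- Where it is better: the stretch from 4 to 12 would be one step shorter than in the chosen plan, and the key step builds a skeletal bond where the chosen one builds none.
- Against it here: the catalyst tells the ketone faces apart by the size contrast of the two flanking groups, and its best substrates are methyl ketones. In A2 the groups are an ortho-alkoxylated aryl ring, twisted out of conjugation, and a branched, Lewis-basic CH2OSi group. The contrast is small and the α-oxygen offers the oxophilic lanthanum a second binding mode. A2 is also enolisable under the basic conditions, and α-oxygenated ketones are activated enough for an uncatalysed background methylene transfer.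
- Comparison: on mechanism the plans are equal in resting all asymmetry on one catalytic event on an achiral substrate. The chosen plan asks its catalyst to distinguish two CH2 groups held in a rigid ring by substituents (aryl against Me3SiO) that differ grossly, which is the more secure demand. On structure, A1 and 12 are equivalent entry points to the same endgame.

Alternative 2: The cut is the C8–O bond.

- Forward key step: Pd2(dba)3, a zerovalent palladium source, with a chiral phosphoramidite ligand ionises the racemic vinyl dioxolanone A5 with loss of CO2. The π-allyl intermediate is captured at its tertiary terminus by water to give the tertiary allylic diol A4.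
- In its favour: the process is stereoconvergent, so both enantiomers of A5 are funnelled into one A4. The C–O bond is made directly at C8.
- Where it is better: conditions are neutral, so the C7 ester can already be in place, whereas the chosen plan must keep O7 silylated.
- Against it here: A4 has the wrong oxidation pattern on its arms. The free CH2OH must become C9 by sulfonylation and closure to the vinyl oxirane A6. Only then can the vinyl group be cut down by ozonolysis and reduction to the C10 hydroxymethyl. The order is rigid, because unmasking the second hydroxymethyl before the first is differentiated would give a triol with two identical arms and erase C8. A5 itself needs a ketone, a vinyl addition and a carbonate formation, with functional groups that do not tolerate organometallic reagents. The ortho substituent on the aryl ring also crowds the π-allyl terminus.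
- Comparison: the final exchange of the aryl silyl ether for the angelate frees a phenoxide next to the oxirane, so the endgame problem is the same (equal). The alternative forms its stereocentre by ionisation and recombination at a tertiary benzylic carbon; the chosen plan uses an SN2 event at a primary carbon and never touches C8. On step economy the alternative is longer by several steps and carries a redox detour in which one carbon is discarded.

Alternative 3: The cut is the aryl C4–C8 bond.

- Forward key step: the titanium phenoxide of phenol A8, generated with Ti(OiPr)4 and a chiral binaphthol ligand, delivers its ortho carbon to the ketone carbonyl of ketoester A9 in a templated Friedel–Crafts hydroxyalkylation, giving the hydroxy ester A7.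
- Where it is better: this is the most convergent of the four plans. Two small fragments are joined, the skeletal bond and the stereocentre form together, and the native phenol serves as directing group. Neither halogen, organolithium nor phenol protection is needed before the key step.
- Step count: to 12 the sequence is about equal to the chosen plan or one step shorter. After the key step come allylation of the phenol, reduction of the ester, sulfonylation of the new primary hydroxyl with ring closure to A1, and fluoride.
- Against it here: enantioselective versions of this reaction rest on very electrophilic partners, and A9 is an enolisable pyruvate with a β-silyloxy group that can eliminate. Attack must be steered to one of two ortho positions and away from the para position. A7 carries a phenol beside an ester and can lactonise. The later reduction and selective sulfonylation add chemoselectivity questions the chosen plan does not have.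
- Comparison: on mechanism the alternative needs regio-, enantio- and chemoselectivity in one step, while the chosen plan needs only group selectivity between two CH2 groups. On structure both converge on the same epoxy diol.

Key step: step 6

Remarks before the route:

- The sense of induction of the squaramide is assumed by analogy with simpler 3,3-disubstituted oxetanes. The catalyst enantiomer that delivers (S)-10 is used; both antipodes are equally accessible.
- The descriptor at C8 changes from S (10, 11, 12) to R (14, 16, 18) only through CIP priorities. No bond at C8 is touched after step 6.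

## Route

Step 1
Reactants: 1 methyl 4-bromo-3-hydroxybenzoate
Product: 2 methyl 4-bromo-3-(prop-2-en-1-yloxy)benzoate
Conditions: allyl bromide (1.2 equiv), K2CO3 (2 equiv), DMF, rt
Reagents that add atoms: allyl bromide, C=CCBr
Why: Williamson ether synthesis: the phenoxide is alkylated on oxygen by the allylic bromide, and the methyl ester is inert to carbonate in DMF.

Step 2
Reactants: 2 methyl 4-bromo-3-(prop-2-en-1-yloxy)benzoate
Product: 3 [4-bromo-3-(prop-2-en-1-yloxy)phenyl]methanol
Conditions: i-Bu2AlH (2.5 equiv), CH2Cl2, −78 to 0 °C; aq. potassium sodium tartrate
Reagents that add atoms: none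
Why: Hydride reduction of the ester to the primary benzylic alcohol; the aluminium hydride at low temperature leaves the aryl bromide and the allyl ether alone, where a stronger hydride could debrominate.

Step 3
Reactants: 3 [4-bromo-3-(prop-2-en-1-yloxy)phenyl]methanol
Product: 4 {[4-bromo-3-(prop-2-en-1-yloxy)phenyl]methoxy}tri(propan-2-yl)silane
Conditions: i-Pr3SiCl (1.2 equiv), imidazole (2.5 equiv), DMF, rt
Reagents that add atoms: chlorotri(propan-2-yl)silane, CC(C)[Si](Cl)(C(C)C)C(C)C
Why: Imidazole-promoted silylation of a primary alcohol; the bulky silyl ether is chosen because it must survive n-BuLi in step 4 and the silyl bromide in step 6 and still leave with fluoride in step 7.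

Step 4
Reactants: 4 {[4-bromo-3-(prop-2-en-1-yloxy)phenyl]methoxy}tri(propan-2-yl)silane, 5 oxetan-3-one
Product: 7 3-[2-(prop-2-en-1-yloxy)-4-({[tri(propan-2-yl)silyl]oxy}methyl)phenyl]oxetan-3-ol, via aryllithium 6 (not isolated)
Conditions: n-BuLi (1.05 equiv), THF, −78 °C, 20 min; then 5 (1.3 equiv), −78 to −40 °C; aq. NH4Cl
Reagents that add atoms: none
Why: Bromine–lithium exchange is faster at −78 °C than any deprotonation or carbolithiation involving the allyl ether, and the aryllithium then undergoes 1,2-addition to the strained, electrophilic ketone; the product is achiral, so no stereochemical question arises.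

Step 5
Reactants: 7 3-[2-(prop-2-en-1-yloxy)-4-({[tri(propan-2-yl)silyl]oxy}methyl)phenyl]oxetan-3-ol
Product: 8 trimethyl({3-[2-(prop-2-en-1-yloxy)-4-({[tri(propan-2-yl)silyl]oxy}methyl)phenyl]oxetan-3-yl}oxy)silane
Conditions: Me3SiCl (1.5 equiv), imidazole (3 equiv), DMF, 0 °C to rt; chromatography on Et3N-treated silica, azeotropic drying
Reagents that add atoms: chlorotrimethylsilane, C[Si](C)(C)Cl
Why: Silylation of the tertiary alcohol removes the last protic group, so that the silyl bromide of step 6 cannot generate HBr; the buffered conditions are too weakly Lewis acidic to open the oxetane.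

Step 6
Reactants: 8 trimethyl({3-[2-(prop-2-en-1-yloxy)-4-({[tri(propan-2-yl)silyl]oxy}methyl)phenyl]oxetan-3-yl}oxy)silane, 9 bromotrimethylsilane
Product: 10 (2S)-1-bromo-2-[2-(prop-2-en-1-yloxy)-4-({[tri(propan-2-yl)silyl]oxy}methyl)phenyl]-2,3-bis(trimethylsilyloxy)propane
Conditions: chiral squaramide hydrogen-bond donor (one N bearing an electron-poor aryl group, the other a tert-leucine 2-arylpyrrolidine amide; 10 mol%), 9 (1.3 equiv), t-BuOMe, −78 °C; Et3N quench, filtration, evaporation; crude 10 used directly
Reagents that add atoms: none
Why: The two squaramide N–H bonds bind the bromide of 9, which raises the silylating power of silicon and transfers Me3Si to the most Lewis-basic oxygen, the oxetane oxygen, giving a silyloxetanium ion paired with catalyst-bound bromide. Within this chiral ion pair bromide attacks one of the two enantiotopic ring CH2 groups in an SN2 step driven by release of ring strain, forming the C9–Br bond and leaving the former ring oxygen as the Me3SiO group on C10. The closest known reaction type is the hydrogen-bond-donor-catalysed enantioselective opening of 3-substituted and 3,3-disubstituted oxetanes by a silyl bromide. No ring is closed and no skeletal bond is formed; the four-membered ring is opened. C8 becomes stereogenic only because its two CH2 arms become different, so its configuration is set entirely by the catalyst, the sole chiral element present, and the catalyst enantiomer giving (S)-10 is used. The step needs enantiotopic-group selectivity and a silent racemic background: the aryl and Me3SiO groups on C8 differ sharply in shape and π-character, which gives the catalyst a clear handle, and with every hydroxyl silylated no HBr can form. The allyl ether and the hindered silyl ethers are far weaker silyl acceptors than the strained cyclic ether, so the oxetane should react selectively at −78 °C.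

Step 7
Reactants: 10 (2S)-1-bromo-2-[2-(prop-2-en-1-yloxy)-4-({[tri(propan-2-yl)silyl]oxy}methyl)phenyl]-2,3-bis(trimethylsilyloxy)propane
Product: 12 {(2S)-2-[4-(hydroxymethyl)-2-(prop-2-en-1-yloxy)phenyl]oxiran-2-yl}methanol, via bromo triol 11 (not isolated)
Conditions: Bu4NF (4 equiv), THF, 0 °C to rt
Reagents that add atoms: none
Why: Fluoride cleaves the two Me3Si ethers and the i-Pr3Si ether at once, and the tertiary alkoxide then displaces the neopentyl-type bromide in an intramolecular Williamson reaction (3-exo-tet), which should outrun the 4-exo-tet closure of the primary alkoxide and any intermolecular substitution. No bond to C8 is broken, so its configuration is retained, and a Payne rearrangement of 12 would be degenerate and return the same enantiomer.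

Step 8
Reactants: 12 {(2S)-2-[4-(hydroxymethyl)-2-(prop-2-en-1-yloxy)phenyl]oxiran-2-yl}methanol, 13 (2R)-2-methylbutanoic acid
Product: 14 {(2R)-2-[4-({[(2R)-2-methylbutanoyl]oxy}methyl)-2-(prop-2-en-1-yloxy)phenyl]oxiran-2-yl}methyl (2R)-2-methylbutanoate
Conditions: 13 (2.4 equiv in all, added slowly), DCC (2.6 equiv), DMAP (0.2 equiv), CH2Cl2, 0 °C; then rt
Reagents that add atoms: (2R)-2-methylbutanoic acid (the second equivalent of 13, which acylates the second hydroxyl), CC[C@@H](C)C(=O)O
Why: Steglich esterification of the two primary hydroxyls, each by one equivalent of the same acid, in one operation; adding the acid slowly to carbodiimide and DMAP keeps free acid away from the acid-labile oxirane. The α-alkyl stereocentre of the acyl donor is not expected to epimerise under these mild, ketene-free conditions.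

Step 9
Reactants: 14 {(2R)-2-[4-({[(2R)-2-methylbutanoyl]oxy}methyl)-2-(prop-2-en-1-yloxy)phenyl]oxiran-2-yl}methyl (2R)-2-methylbutanoate, 15 (2Z)-2-methylbut-2-enoic acid (angelic acid)
Product: 18 {(2R)-2-[2-{[(2Z)-2-methylbut-2-enoyl]oxy}-4-({[(2R)-2-methylbutanoyl]oxy}methyl)phenyl]oxiran-2-yl}methyl (2R)-2-methylbutanoate, via free phenol 16 (not isolated), via mixed anhydride 17 (not isolated)
Conditions: Pd(PPh3)4 (5 mol%), morpholine (1.2 equiv), THF, rt; then 17 [2 equiv, preformed from 15, 2,4,6-Cl3C6H2COCl, Et3N, toluene, rt], Et3N, 0 °C to rt, no DMAP
Reagents that add atoms: none
Why: Tsuji–Trost deallylation: zerovalent palladium ionises the aryl allyl ether to a π-allylpalladium phenoxide and morpholine takes the allyl group. The phenoxide is then acylated at once by the Yamaguchi mixed anhydride at its less hindered angeloyl carbonyl, so the free phenol never accumulates beside the oxirane. Omitting DMAP and working cold avoids the addition–elimination path that turns the Z-enoate into the E isomer.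

## Compound list

1 | methyl 4-bromo-3-hydroxybenzoate | COC(=O)c1ccc(Br)c(O)c1 | starting material
2 | methyl 4-bromo-3-(prop-2-en-1-yloxy)benzoate | COC(=O)c1ccc(Br)c(OCC=C)c1 | intermediate
3 | [4-bromo-3-(prop-2-en-1-yloxy)phenyl]methanol | OCc1ccc(Br)c(OCC=C)c1 | intermediate
4 | {[4-bromo-3-(prop-2-en-1-yloxy)phenyl]methoxy}tri(propan-2-yl)silane | CC(C)[Si](OCc1ccc(Br)c(OCC=C)c1)(C(C)C)C(C)C | intermediate
5 | oxetan-3-one | O=C1COC1 | starting material
6 | [2-(prop-2-en-1-yloxy)-4-({[tri(propan-2-yl)silyl]oxy}methyl)phenyl]lithium | [Li]c1ccc(CO[Si](C(C)C)(C(C)C)C(C)C)cc1OCC=C | intermediate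
7 | 3-[2-(prop-2-en-1-yloxy)-4-({[tri(propan-2-yl)silyl]oxy}methyl)phenyl]oxetan-3-ol | OC1(COC1)c1ccc(CO[Si](C(C)C)(C(C)C)C(C)C)cc1OCC=C | intermediate
8 | trimethyl({3-[2-(prop-2-en-1-yloxy)-4-({[tri(propan-2-yl)silyl]oxy}methyl)phenyl]oxetan-3-yl}oxy)silane | C=CCOc1cc(CO[Si](C(C)C)(C(C)C)C(C)C)ccc1C1(O[Si](C)(C)C)COC1 | intermediate
9 | bromotrimethylsilane | C[Si](C)(C)Br | starting material
10 | (2S)-1-bromo-2-[2-(prop-2-en-1-yloxy)-4-({[tri(propan-2-yl)silyl]oxy}methyl)phenyl]-2,3-bis(trimethylsilyloxy)propane | C=CCOc1cc(CO[Si](C(C)C)(C(C)C)C(C)C)ccc1[C@](O[Si](C)(C)C)(CO[Si](C)(C)C)CBr | intermediate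
11 | (2S)-3-bromo-2-[4-(hydroxymethyl)-2-(prop-2-en-1-yloxy)phenyl]propane-1,2-diol | C=CCOc1cc(CO)ccc1[C@](O)(CO)CBr | intermediate
12 | {(2S)-2-[4-(hydroxymethyl)-2-(prop-2-en-1-yloxy)phenyl]oxiran-2-yl}methanol | C=CCOc1cc(CO)ccc1[C@]1(CO)CO1 | intermediate
13 | (2R)-2-methylbutanoic acid | CC[C@@H](C)C(=O)O | starting material
14 | {(2R)-2-[4-({[(2R)-2-methylbutanoyl]oxy}methyl)-2-(prop-2-en-1-yloxy)phenyl]oxiran-2-yl}methyl (2R)-2-methylbutanoate | C=CCOc1cc(COC(=O)[C@H](C)CC)ccc1[C@]1(COC(=O)[C@H](C)CC)CO1 | intermediate
15 | (2Z)-2-methylbut-2-enoic acid (angelic acid) | C/C=C(/C)C(=O)O | starting material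
16 | {(2R)-2-[2-hydroxy-4-({[(2R)-2-methylbutanoyl]oxy}methyl)phenyl]oxiran-2-yl}methyl (2R)-2-methylbutanoate | Oc1cc(COC(=O)[C@H](C)CC)ccc1[C@]1(COC(=O)[C@H](C)CC)CO1 | intermediate
17 | (2Z)-2-methylbut-2-enoic 2,4,6-trichlorobenzoic anhydride | C/C=C(/C)C(=O)OC(=O)c1c(Cl)cc(Cl)cc1Cl | intermediate
18 | {(2R)-2-[2-{[(2Z)-2-methylbut-2-enoyl]oxy}-4-({[(2R)-2-methylbutanoyl]oxy}methyl)phenyl]oxiran-2-yl}methyl (2R)-2-methylbutanoate (CNP0166772.1) | C/C=C(/C)C(=O)Oc1cc(COC(=O)[C@H](C)CC)ccc1[C@]1(COC(=O)[C@H](C)CC)CO1 | target

## Step count and least certain steps

Total step count: 9. Longest linear sequence: 9 steps (1 to 18); 5, 9, 13 and 15 enter as purchased reagents.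

**Step 6 (key step).** The catalyst may discriminate poorly between the two ring CH2 groups, because the ortho-allyloxy group twists the aryl ring and crowds C8 beyond what simpler oxetanes present. A racemic background opening by HBr from traces of moisture is also possible, as is attack of the silyl bromide on the benzylic silyl ether. The fallback sets out from 4 and returns at 12, and replaces the desymmetrisation by a Sharpless asymmetric epoxidation. Magnesium insertion into 4 in THF would give the arylmagnesium bromide F1. CuI-catalysed carbomagnesiation of prop-2-yn-1-ol (premetalated with i-PrMgCl) should place the aryl group on the internal alkyne carbon and give the 2-arylallyl alcohol F2. Epoxidation with Ti(OiPr)4, L-(+)-diisopropyl tartrate and t-BuOOH over 4 Å molecular sieves in CH2Cl2 at −20 °C should deliver oxygen to the face that gives the (S)-epoxy alcohol F3; the isolated allyl ether is not a substrate for the titanium catalyst. Bu4NF then removes the silyl group and gives 12.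

**Step 9.** The liberated ortho-hydroxyaryl oxirane may decompose by intramolecular opening or rearrangement before it is acylated. The angeloyl group may isomerise from Z to E through conjugate addition–elimination by amine or phosphine, and the aryl ester may suffer aminolysis by residual morpholine. The fallback sets out from 14 and returns at 18, as a transprotection in which the phenol is never free. Pd(PPh3)4-catalysed hydrostannolysis of the allyl ether with Bu3SnH in CH2Cl2 would give the tributylstannyl aryl ether F4 and propene. F4 is acylated in the same flask at 0 °C by (2Z)-2-methylbut-2-enoyl chloride F5, made from 15 under neutral conditions with 1-chloro-N,N,2-trimethylprop-1-en-1-amine, so that no amine is present at any point.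

**Step 7.** 4-exo-tet closure by the primary alkoxide may compete, which would return material to an achiral oxetane, and the strongly basic alkoxides may open the product oxirane intermolecularly. The fallback sets out from 10 and returns at 14, changing the order of events so that the ring is closed last. Fluoride buffered with acetic acid (Bu4NF/AcOH 1:1, THF) removes the silyl groups without forming alkoxides, and the bromo triol 11 is isolated. The two primary hydroxyls of 11 are esterified with two equivalents of 13 (DCC, DMAP), while the tertiary hydroxyl stays free, to give the bromohydrin diester F6. Cs2CO3 in MeCN then closes the oxirane to 14; with O10 acylated no oxetane can form, and the esterification no longer has to be run on the acid-sensitive oxirane.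

**Step 4.** Proton transfer from 5 to the basic aryllithium and self-condensation of the ketone may lower the conversion. If the exchange mixture warms, intramolecular carbolithiation of the allyl ether by 6 or attack of n-BuLi on the allyl ether may follow. The fallback sets out from 4 and returns at 7, avoiding alkyllithium altogether. Direct insertion of magnesium into 4 in the presence of LiCl would give the arylmagnesium bromide–lithium chloride complex F7, which is added to 5 precomplexed with LaCl3·2LiCl; this favours carbonyl addition of the less basic organomagnesium over deprotonation.

## Further compounds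

F1 | step 6 | bromo[2-(prop-2-en-1-yloxy)-4-({[tri(propan-2-yl)silyl]oxy}methyl)phenyl]magnesium | Br[Mg]c1ccc(CO[Si](C(C)C)(C(C)C)C(C)C)cc1OCC=C
F2 | step 6 | 2-[2-(prop-2-en-1-yloxy)-4-({[tri(propan-2-yl)silyl]oxy}methyl)phenyl]prop-2-en-1-ol | C=C(CO)c1ccc(CO[Si](C(C)C)(C(C)C)C(C)C)cc1OCC=C
F3 | step 6 | {(2S)-2-[2-(prop-2-en-1-yloxy)-4-({[tri(propan-2-yl)silyl]oxy}methyl)phenyl]oxiran-2-yl}methanol | C=CCOc1cc(CO[Si](C(C)C)(C(C)C)C(C)C)ccc1[C@]1(CO)CO1
F4 | step 9 | {(2R)-2-[4-({[(2R)-2-methylbutanoyl]oxy}methyl)-2-[(tributylstannyl)oxy]phenyl]oxiran-2-yl}methyl (2R)-2-methylbutanoate | CCCC[Sn](CCCC)(CCCC)Oc1cc(COC(=O)[C@H](C)CC)ccc1[C@]1(COC(=O)[C@H](C)CC)CO1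
F5 | step 9 | (2Z)-2-methylbut-2-enoyl chloride | C/C=C(/C)C(Cl)=O
F6 | step 7 | (2S)-3-bromo-2-hydroxy-2-[4-({[(2R)-2-methylbutanoyl]oxy}methyl)-2-(prop-2-en-1-yloxy)phenyl]propyl (2R)-2-methylbutanoate | C=CCOc1cc(COC(=O)[C@H](C)CC)ccc1[C@](O)(COC(=O)[C@H](C)CC)CBr
F7 | step 4 | bromo[2-(prop-2-en-1-yloxy)-4-({[tri(propan-2-yl)silyl]oxy}methyl)phenyl]magnesium–lithium chloride complex | Br[Mg]c1ccc(CO[Si](C(C)C)(C(C)C)C(C)C)cc1OCC=C.[Li+].[Cl-]
A1 | alternative 1 | tert-butyl({(2R)-2-[4-({[tert-butyl(dimethyl)silyl]oxy}methyl)-2-(prop-2-en-1-yloxy)phenyl]oxiran-2-yl}methoxy)dimethylsilane | C=CCOc1cc(CO[Si](C)(C)C(C)(C)C)ccc1[C@]1(CO[Si](C)(C)C(C)(C)C)CO1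
A2 | alternative 1 | 2-{[tert-butyl(dimethyl)silyl]oxy}-1-[4-({[tert-butyl(dimethyl)silyl]oxy}methyl)-2-(prop-2-en-1-yloxy)phenyl]ethan-1-one | C=CCOc1cc(CO[Si](C)(C)C(C)(C)C)ccc1C(=O)CO[Si](C)(C)C(C)(C)C
A3 | alternative 1 | trimethylsulfoxonium iodide | C[S+](C)(C)=O.[I-]
A4 | alternative 2 | [4-[(2R)-1,2-dihydroxybut-3-en-2-yl]-3-{[tri(propan-2-yl)silyl]oxy}phenyl]methyl (2R)-2-methylbutanoate | CC(C)[Si](Oc1cc(COC(=O)[C@H](C)CC)ccc1[C@](O)(C=C)CO)(C(C)C)C(C)C
A5 | alternative 2 | [4-(4-ethenyl-2-oxo-1,3-dioxolan-4-yl)-3-{[tri(propan-2-yl)silyl]oxy}phenyl]methyl (2R)-2-methylbutanoate, racemic at the dioxolanone carbon | CC(C)[Si](Oc1cc(COC(=O)[C@H](C)CC)ccc1C1(C=C)COC(=O)O1)(C(C)C)C(C)C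
A6 | alternative 2 | [4-[(2R)-2-ethenyloxiran-2-yl]-3-{[tri(propan-2-yl)silyl]oxy}phenyl]methyl (2R)-2-methylbutanoate | CC(C)[Si](Oc1cc(COC(=O)[C@H](C)CC)ccc1[C@]1(C=C)CO1)(C(C)C)C(C)C
A7 | alternative 3 | methyl (2S)-3-{[tert-butyl(dimethyl)silyl]oxy}-2-[4-({[tert-butyl(dimethyl)silyl]oxy}methyl)-2-hydroxyphenyl]-2-hydroxypropanoate | Oc1cc(CO[Si](C)(C)C(C)(C)C)ccc1[C@](O)(CO[Si](C)(C)C(C)(C)C)C(=O)OC
A8 | alternative 3 | 3-({[tert-butyl(dimethyl)silyl]oxy}methyl)phenol | Oc1cccc(CO[Si](C)(C)C(C)(C)C)c1
A9 | alternative 3 | methyl 3-{[tert-butyl(dimethyl)silyl]oxy}-2-oxopropanoate | COC(=O)C(=O)CO[Si](C)(C)C(C)(C)C
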